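**Retrosynthetic overview**
1. Numbering: ring B (seven-membered) is C1(=CH2)–C2–C3(O-acyl)–C4–C5(Me)–C9(OH)–C10(OH); ring A (five-membered) is C4–C5–C6–C7–C8(OH)(iPr). The strategy rests on C5 (quaternary, methyl-bearing) being β and C4 being α to C8, which can be a ketone.
2. Late stage: the C3 isovalerate, the cis-9,10-diol and the C1 methylidene come from a C1 enone (osmylation anti to the C5 methyl, acetonide, Wittig). The enone comes from allylic oxidation of a C9=C10 cycloheptene.
3. Ring B is closed at C9=C10 by ring-closing metathesis between a C5 vinyl group and the butenyl chain on C3. The C8 isopropyl group is added to the ring A ketone anti to the C4 side chain.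
4. Key disconnection: C5–C9 and C4–C3 are both made on 3-methylcyclopent-2-en-1-one by enantioselective conjugate addition of a 1-(trimethylsilyl)vinyl alane and aldol trapping of the enolate with pent-4-enal.
5. Ring order: ring A is bought as the enone; ring B is formed in step 6.

Key step: step 2

Convention: β is the face of the C5 methyl group, α the opposite face; the bicyclic compounds are described with the numbering above.
Assumption: L* is a sulfonate-bearing chiral carbene, (4,5-diphenylimidazolin-2-ylidene with N-(2,6-diethylphenyl) and N-(2-sulfonatoaryl) groups); the antipode that gives the (S) quaternary centre at C5 is used, and both antipodes are available from the two enantiomers of 1,2-diphenylethylenediamine.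

**Route**

Step 1
Reactants: 1 ethynyltrimethylsilane
Product: 2 diisobutyl[1-(trimethylsilyl)ethenyl]aluminium
Conditions: i-Bu2AlH (1.0 equiv), hexanes/THF 5:1, 55 °C, 2 h
Reagents that add atoms: diisobutylaluminium hydride, CC(C)C[AlH]CC(C)C
Why: Syn hydroalumination of a silylalkyne puts aluminium on the silicon-bearing carbon, where the C–Al bond is stabilised, so the 1-silylvinyl alane forms without a catalyst; the solution is used as such in step 2.

Step 2
Reactants: 3 3-methylcyclopent-2-en-1-one; 2 diisobutyl[1-(trimethylsilyl)ethenyl]aluminium; 4 pent-4-enal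
Product: 7 (2S,3S)-2-[(1S)-1-hydroxypent-4-en-1-yl]-3-methyl-3-[1-(trimethylsilyl)ethenyl]cyclopentan-1-one, via aluminium enolate 5 (not isolated), via aluminium aldolate 6 (not isolated)
Conditions: Cu(OTf)2 (5 mol%), [Ag(L*)]2 (2.5 mol%), 2 (1.5 equiv), THF, −78 °C; then 4 (3 equiv), −78 → −40 °C; aq. potassium sodium tartrate
Reagents that add atoms: none
Why: The alane passes its 1-silylvinyl group to the copper–carbene complex, and the alkenylcopper adds to C5 of 3 on the enone face fixed by the sulfonate-bridged ligand, so the quaternary centre forms as (S) and the regiodefined aluminium enolate 5 is released. Enolate 5 then adds to pent-4-enal through an aluminium-bridged six-membered chair transition state to give aldolate 6, which is hydrolysed to 7. The closest known reaction types are the copper–carbene-catalysed enantioselective conjugate addition of silyl-substituted vinylalanes to β-methyl cyclic enones and the aldol reaction of dialkylaluminium enolates made by conjugate addition. No ring is closed; the two new bonds are C5–C9 and C4–C3. C4 is set by approach of the aldehyde to the enolate face opposite the bulky silylvinyl group (cis to the methyl), and C3 by the ring-locked (E)-enolate, which places the aldehyde chain equatorial in the chair and gives the anti aldol. The step needs 1,4- over 1,2-addition, secured by copper catalysis at low temperature, and aldol reaction in preference to attack of residual alane on the aldehyde, secured by excess aldehyde and the higher nucleophilicity of the enolate.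

Step 3
Reactants: 7 aldol
Product: 8 (2S,3S)-3-methyl-2-{(1S)-1-[(triisopropylsilyl)oxy]pent-4-en-1-yl}-3-[1-(trimethylsilyl)ethenyl]cyclopentan-1-one
Conditions: TIPSOTf (1.3 equiv), 2,6-lutidine, CH2Cl2, −78 → 0 °C
Reagents that add atoms: triisopropylsilyl trifluoromethanesulfonate, CC(C)[Si](OS(=O)(=O)C(F)(F)F)(C(C)C)C(C)C
Why: Silyl triflate/lutidine silylation of the hindered secondary alcohol is faster than ketone enolisation at low temperature and the non-nucleophilic base avoids retro-aldol cleavage; the triisopropylsilyl group is chosen to survive the acid of step 4, and no stereocentre is touched.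

Step 4
Reactants: 8 silyl ether
Product: 9 (2S,3R)-3-ethenyl-3-methyl-2-{(1S)-1-[(triisopropylsilyl)oxy]pent-4-en-1-yl}cyclopentan-1-one
Conditions: CF3CO2H (5 equiv), CH2Cl2, 0 °C → rt
Reagents that add atoms: none
Why: Electrophilic protodesilylation of the vinylsilane: ipso protonation gives the β-silyl-stabilised cation, which loses the trimethylsilyl group to trifluoroacetate and leaves the C5 vinyl group, while the hindered silyl ether and the terminal alkene tolerate dilute anhydrous acid (the descriptor at C5 changes only through priorities).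

Step 5
Reactants: 9 vinyl ketone
Product: 10 (1R,2S,3R)-3-ethenyl-3-methyl-1-(propan-2-yl)-2-{(1S)-1-[(triisopropylsilyl)oxy]pent-4-en-1-yl}cyclopentan-1-ol
Conditions: i-PrMgCl, CeCl3 (anhydrous), THF, −78 → 0 °C; aq. NH4Cl
Reagents that add atoms: isopropylmagnesium chloride, CC(C)[Mg]Cl
Why: Organocerium addition (Imamoto conditions) to a hindered, enolisable ketone suppresses enolisation and β-hydride reduction, and the reagent should approach C8 from the α face, anti to the adjacent C4 side chain, so the hydroxyl ends up β (8R).

Step 6
Reactants: 10 diene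
Product: 11 trans-fused hydroazulene: ring B cycloheptene with C9=C10 and C1H2; 3α-triisopropylsilyloxy, 4α-H, 5β-methyl, 8β-hydroxy, 8α-isopropyl
Conditions: second-generation Grubbs catalyst RuCl2(=CHPh)(PCy3)(H2IMes) (5 mol%), CH2Cl2 (5 mM), 40 °C
Reagents that add atoms: none
Why: Ring-closing metathesis: the catalyst loads on the unhindered terminal alkene and closes onto the neopentyl C5 vinyl group with loss of ethene, a seven-membered ring spanning the trans-disposed arms on ring A without strain and fixing the cis C9=C10 geometry.

Step 7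
Reactants: 11 cycloheptene
Product: 12 enone: as 11 with a C1 ketone conjugated to C9=C10
Conditions: Rh2(cap)4 (cap = caprolactamate, 1 mol%), t-BuOOH (5 equiv), K2CO3, CH2Cl2, rt
Reagents that add atoms: tert-butyl hydroperoxide, CC(C)(C)OO
Why: Dirhodium-catalysed allylic oxidation: the tert-butylperoxyl radical abstracts hydrogen from C1, the only allylic C–H position because C5 is quaternary, and the allyl radical is trapped at the unhindered C1 terminus, the mixed peroxide collapsing to the conjugated C1 ketone.

Step 8
Reactants: 12 enone
Product: 13 dihydroxy ketone: C1 ketone, 9α,10α-diol, otherwise as 11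
Conditions: OsO4 (5 mol%), N-methylmorpholine N-oxide (1.5 equiv), citric acid (1 equiv), t-BuOH/H2O 1:1, rt
Reagents that add atoms: osmium tetroxide, O=[Os](=O)(=O)=O; N-methylmorpholine N-oxide, C[N+]1([O-])CCOCC1
Why: Osmium tetroxide syn-dihydroxylation under the acid-buffered catalytic protocol suited to electron-poor alkenes; the reagent should add to the α face of C9=C10, anti to the axial C5 methyl next to C9, which sets the 9α,10α cis diol, and the acidic medium prevents retro-aldol cleavage of the product.

Step 9
Reactants: 13 dihydroxy ketone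
Product: 14 acetonide: 9α,10α-O-isopropylidene derivative of 13
Conditions: Me2C(OMe)2, PPTS (cat.), CH2Cl2, rt
Reagents that add atoms: 2,2-dimethoxypropane, COC(C)(C)OC
Why: Acid-catalysed transketalisation forms the five-membered acetonide of the cis diol, the tertiary C8 hydroxyl having no cis partner and staying free, and the masked diol can no longer undergo retro-aldol or α-ketol reactions in step 10.

Step 10
Reactants: 14 acetonide ketone
Product: 15 methylidene acetonide: C1=CH2, 9α,10α-O-isopropylidene, 3α-triisopropylsilyloxy, 8β-hydroxy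
Conditions: Ph3PCH3Br (4 equiv), KOtBu (3.8 equiv), THF, 0 °C → rt
Reagents that add atoms: methyltriphenylphosphonium bromide, C[P+](c1ccccc1)(c1ccccc1)c1ccccc1.[Br-]
Why: Wittig methylenation of the C1 ketone: addition of the ylide to the unhindered carbonyl is faster than enolisation, so the C10 centre and the β-oxygen groups at C3 and C9 are kept, and the extra ylide only deprotonates the C8 hydroxyl.

Step 11
Reactants: 15 methylidene acetonide
Product: 16 alcohol: 15 with free 3α-hydroxyl
Conditions: TBAF (3 equiv), THF, rt → 40 °C
Reagents that add atoms: none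
Why: Fluoride-mediated desilylation, driven by the Si–F bond, leaves the acetonide, the 1,1-disubstituted alkene and the tertiary alcohol untouched.

Step 12
Reactants: 16 alcohol
Product: 17 ester: 3α-(3-methylbutanoyloxy) acetonide
Conditions: 3-methylbutanoyl chloride (1.5 equiv), pyridine, DMAP (cat.), CH2Cl2, 0 °C → rt
Reagents that add atoms: 3-methylbutanoyl chloride, CC(C)CC(=O)Cl
Why: DMAP-catalysed acylation of the secondary C3 alcohol; the tertiary C8 alcohol next to the isopropyl group is not acylated under these conditions, so it needs no protection.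

Step 13
Reactants: 17 ester acetonide
Product: 18 CNP0204264.1, (3R,3aS,4S,7R,8S,8aS)-3,7,8-trihydroxy-8a-methyl-6-methylidene-3-(propan-2-yl)decahydroazulen-4-yl 3-methylbutanoate
Conditions: AcOH/H2O 4:1, 45 °C
Reagents that add atoms: none
Why: Mild aqueous acid hydrolysis of the acetonide gives the cis diol; acetic acid is too weak to ionise the allylic C10–O bond or the tertiary C8 alcohol and does not cleave the ester.

**Compound list**
1 | ethynyltrimethylsilane | C#C[Si](C)(C)C | starting material
2 | diisobutyl[1-(trimethylsilyl)ethenyl]aluminium | C=C([Si](C)(C)C)[Al](CC(C)C)CC(C)C | intermediate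
3 | 3-methylcyclopent-2-en-1-one | CC1=CC(=O)CC1 | starting material
4 | pent-4-enal | C=CCCC=O | starting material
5 | diisobutylaluminium (3S)-3-methyl-3-[1-(trimethylsilyl)ethenyl]cyclopent-1-en-1-olate | CC(C)C[Al](CC(C)C)OC1=C[C@](C)(CC1)C(=C)[Si](C)(C)C | intermediate
6 | diisobutylaluminium aldolate of 7 | C=CCC[C@H](O[Al](CC(C)C)CC(C)C)[C@@H]1[C@](C)(CCC1=O)C(=C)[Si](C)(C)C | intermediate
7 | (2S,3S)-2-[(1S)-1-hydroxypent-4-en-1-yl]-3-methyl-3-[1-(trimethylsilyl)ethenyl]cyclopentan-1-one | C=CCC[C@H](O)[C@@H]1[C@](C)(CCC1=O)C(=C)[Si](C)(C)C | intermediate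
8 | (2S,3S)-3-methyl-2-{(1S)-1-[(triisopropylsilyl)oxy]pent-4-en-1-yl}-3-[1-(trimethylsilyl)ethenyl]cyclopentan-1-one | C=CCC[C@H](O[Si](C(C)C)(C(C)C)C(C)C)[C@@H]1[C@](C)(CCC1=O)C(=C)[Si](C)(C)C | intermediate
9 | (2S,3R)-3-ethenyl-3-methyl-2-{(1S)-1-[(triisopropylsilyl)oxy]pent-4-en-1-yl}cyclopentan-1-one | C=CCC[C@H](O[Si](C(C)C)(C(C)C)C(C)C)[C@@H]1[C@](C)(CCC1=O)C=C | intermediate
10 | (1R,2S,3R)-3-ethenyl-3-methyl-1-(propan-2-yl)-2-{(1S)-1-[(triisopropylsilyl)oxy]pent-4-en-1-yl}cyclopentan-1-ol | C=CCC[C@H](O[Si](C(C)C)(C(C)C)C(C)C)[C@@H]1[C@](C)(CC[C@@]1(O)C(C)C)C=C | intermediate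
11 | trans-fused hydroazulene, C9=C10, 3α-OTIPS, 4α-H, 5β-Me, 8β-OH, 8α-iPr | C1C[C@H](O[Si](C(C)C)(C(C)C)C(C)C)[C@@H]2[C@](C)(CC[C@@]2(O)C(C)C)C=C1 | intermediate
12 | C1 enone of 11 (C1=O, C9=C10) | O=C1C[C@H](O[Si](C(C)C)(C(C)C)C(C)C)[C@@H]2[C@](C)(CC[C@@]2(O)C(C)C)C=C1 | intermediate
13 | C1 ketone with 9α,10α-diol | O=C1C[C@H](O[Si](C(C)C)(C(C)C)C(C)C)[C@@H]2[C@](C)(CC[C@@]2(O)C(C)C)[C@H](O)[C@@H]1O | intermediate
14 | 9α,10α-acetonide of 13 | O=C1C[C@H](O[Si](C(C)C)(C(C)C)C(C)C)[C@@H]2[C@](C)(CC[C@@]2(O)C(C)C)[C@H](OC(C)(C)O3)[C@@H]13 | intermediate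
15 | 1-methylidene acetonide, 3α-OTIPS | C=C1C[C@H](O[Si](C(C)C)(C(C)C)C(C)C)[C@@H]2[C@](C)(CC[C@@]2(O)C(C)C)[C@H](OC(C)(C)O3)[C@@H]13 | intermediate
16 | 1-methylidene acetonide, 3α-OH | C=C1C[C@H](O)[C@@H]2[C@](C)(CC[C@@]2(O)C(C)C)[C@H](OC(C)(C)O3)[C@@H]13 | intermediate
17 | 1-methylidene acetonide, 3α-(3-methylbutanoyloxy) | C=C1C[C@H](OC(=O)CC(C)C)[C@@H]2[C@](C)(CC[C@@]2(O)C(C)C)[C@H](OC(C)(C)O3)[C@@H]13 | intermediate
18 | CNP0204264.1, (3R,3aS,4S,7R,8S,8aS)-3,7,8-trihydroxy-8a-methyl-6-methylidene-3-(propan-2-yl)decahydroazulen-4-yl 3-methylbutanoate | C=C1C[C@H](OC(=O)CC(C)C)[C@@H]2[C@](C)(CC[C@@]2(O)C(C)C)[C@H](O)[C@@H]1O | target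

**Totals**
Total step count: 13. Longest linear sequence: 13 steps (1 → 18).

**Steps most likely to fail**

Step 2. The hindered aluminium enolate may add to the aldehyde too slowly, so that residual alane consumes the aldehyde, or the aldol may pass through an open transition state with poor anti selectivity. The fallback sets out from 3 (with 2) and comes back at 7. The conjugate addition is run alone and enolate 5 is quenched with Et3SiOTf to give the isolable triethylsilyl enol ether F1. MeLi (THF, 0 °C) cleaves it to the regiodefined lithium enolate F2, which is transmetalated with ZnCl2 if needed and treated with 4 at −78 °C. The closed transition state of the lithium or zinc enolate should give the same anti aldol 7.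

Step 5. Enolisation toward C7 or β-hydride reduction may outrun addition at the congested carbonyl, or the flexible C4 side chain may shield the β face too weakly and allow attack from both faces. The fallback sets out from 9 and comes back at 11, with ring closure and addition in reverse order. Ring-closing metathesis of 9 with the same ruthenium catalyst gives the trans-fused bicyclic ketone F3. Its side chain is tied back into ring B and the β face of the C8 carbonyl is screened by the axial C5 methyl. Addition of i-PrMgCl/CeCl3 to F3 from the α face then gives 11 directly.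

Step 7. The allyl radical may be trapped at C9 instead of C1, giving the transposed enone, or over-oxidation may erode the mass balance. The fallback sets out from 11 and comes back at 12. SeO2 (cat.)/t-BuOOH in CH2Cl2 reacts by an ene reaction followed by a [2,3]-sigmatropic shift, which can only return oxygen to C1, the carbon that loses hydrogen. This gives the allylic alcohol F4 (either C1 epimer), which MnO2 or Dess–Martin periodinane oxidises to 12.

**Further compounds**
F1 | step 2 | triethyl({(3S)-3-methyl-3-[1-(trimethylsilyl)ethenyl]cyclopent-1-en-1-yl}oxy)silane | CC[Si](CC)(CC)OC1=C[C@](C)(CC1)C(=C)[Si](C)(C)C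
F2 | step 2 | lithium (3S)-3-methyl-3-[1-(trimethylsilyl)ethenyl]cyclopent-1-en-1-olate | [Li]OC1=C[C@](C)(CC1)C(=C)[Si](C)(C)C
F3 | step 5 | trans-fused bicyclic C8 ketone, C9=C10, 3α-OTIPS, 4α-H, 5β-Me | C1C[C@H](O[Si](C(C)C)(C(C)C)C(C)C)[C@@H]2[C@](C)(CCC2=O)C=C1
F4 | step 7 | C1 allylic alcohol of 11 (C1 configuration open) | OC1C[C@H](O[Si](C(C)C)(C(C)C)C(C)C)[C@@H]2[C@](C)(CC[C@@]2(O)C(C)C)C=C1
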